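**Retrosynthetic overview**

- Feature: C6 is the γ-carbon of the butenolide O–C6–C7=C11–C12(=O), a latent 2-silyloxyfuran, and C5 is an oxygen-bearing carbon next to quaternary C4. C5–C6 is therefore a vinylogous aldol bond, and forming it closes the ten-membered carbocycle C1–C10.
- Target ⇐ Mitsunobu epoxide closure of the 4,5-diol enal (inversion at C5) ⇐ ten-membered C5 alcohol ⇐ C5–C6 macro-aldol of a seco-aldehyde carrying a γ-unsubstituted butenolide.
- Seco-aldehyde ⇐ C8–C9 allylboration of a butenolide aldehyde with an α-substituted allylboronate (sets C8 and the C1=C10 geometry); allylboronate ⇐ lithiation–borylation of a C1 carbamate with a 2-substituted vinylboronate.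
- Butenolide aldehyde ⇐ 2-butyne-1,4-diol (carbomagnesiation/carboxylation); carbamate ⇐ (S)-2-methylglycidol (C4); vinylboronate ⇐ 2-bromoallyl alcohol.
- Ring order: butenolide (step 1), ten-membered carbocycle (step 16), epoxide (step 19).

Key step: step 16

Remark (assumption): the aldol is taken to give the 5S alcohol predicted by the Felkin–Anh model; germacrane numbering (C1–C15) is used for all compounds.

**Route**

Step 1
Reactants: 1 2-butyne-1,4-diol
Product: 3 3-(hydroxymethyl)-4-vinylfuran-2(5H)-one, via alkenylmagnesium adduct 2 (not isolated)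
Conditions: vinylMgCl (4 equiv), THF/cyclohexane, 70 °C; then CO2 (g), 0 °C; 2 M HCl
Reagents that add atoms: vinylmagnesium chloride C=C[Mg]Cl; carbon dioxide O=C=O
Why: Alkoxide-directed anti-carbomagnesiation of the propargylic diol puts the vinyl group (C8, C9) on C7 and magnesium on C11 cis to the C6 CH2O group, so carboxylation (C12) and acidification lactonise directly to the γ-unsubstituted butenolide (magnesium-mediated carbometallation of propargyl alcohols with CO2 trapping).

Step 2
Reactants: 3 3-(hydroxymethyl)-4-vinylfuran-2(5H)-one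
Product: 4 (2-oxo-4-vinyl-2,5-dihydrofuran-3-yl)methyl acetate
Conditions: Ac2O, pyridine, DMAP (cat.), CH2Cl2, 0 °C
Reagents that add atoms: acetic anhydride CC(=O)OC(C)=O
Why: DMAP-catalysed O-acetylation of the primary allylic alcohol installs the C13 acetate of the target before the aldehyde is unmasked, the butenolide being inert to pyridine at 0 °C.

Step 3
Reactants: 4 (2-oxo-4-vinyl-2,5-dihydrofuran-3-yl)methyl acetate
Product: 6 (4-formyl-2-oxo-2,5-dihydrofuran-3-yl)methyl acetate, via secondary ozonide 5 (not isolated)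
Conditions: O3, CH2Cl2, −78 °C; then PPh3, −78 °C to rt; used at once
Reagents that add atoms: ozone [O-][O+]=O
Why: Ozonolysis with reductive work-up cleaves the electron-richer monosubstituted vinyl group in preference to the tetrasubstituted, ester-conjugated butenolide alkene and leaves C8 as the aldehyde.

Step 4
Reactants: 7 2-bromoprop-2-en-1-ol
Product: 8 [(2-bromoprop-2-en-1-yl)oxy](tert-butyl)dimethylsilane
Conditions: TBSCl, imidazole, CH2Cl2, 0 °C to rt
Reagents that add atoms: tert-butyldimethylsilyl chloride CC(C)(C)[Si](C)(C)Cl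
Why: Standard imidazole-mediated silylation of the primary allylic alcohol protects the future C14 oxygen.

Step 5
Reactants: 8 [(2-bromoprop-2-en-1-yl)oxy](tert-butyl)dimethylsilane
Product: 9 tert-butyldimethyl{[2-(4,4,5,5-tetramethyl-1,3,2-dioxaborolan-2-yl)prop-2-en-1-yl]oxy}silane
Conditions: B2pin2, PdCl2(PPh3)2 (3 mol %), PPh3, KOPh, toluene, 50 °C
Reagents that add atoms: bis(pinacolato)diboron CC1(C)OB(OC1(C)C)B1OC(C)(C)C(C)(C)O1
Why: Miyaura borylation (zerovalent palladium formed in situ, phenoxide as base) of the 1-alkenyl bromide exchanges bromine for the pinacolboryl group without touching the allylic silyl ether.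

Step 6
Reactants: 10 (S)-2-methylglycidol
Product: 11 (R)-2-{[(4-methoxybenzyl)oxy]methyl}-2-methyloxirane
Conditions: NaH, PMBCl, Bu4NI (cat.), THF/DMF, 0 °C to rt
Reagents that add atoms: 4-methoxybenzyl chloride COc1ccc(CCl)cc1
Why: Williamson etherification of the primary alkoxide masks the future C5 oxygen as a PMB ether; the quaternary centre (C4) is untouched and its descriptor changes from S to R only through the priority rules.

Step 7
Reactants: 11 (R)-2-{[(4-methoxybenzyl)oxy]methyl}-2-methyloxirane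
Product: 12 (R)-1-[(4-methoxybenzyl)oxy]-2-methylpent-4-en-2-ol
Conditions: vinylMgBr, CuI (10 mol %), THF, −40 to 0 °C; aq. NH4Cl
Reagents that add atoms: vinylmagnesium bromide C=C[Mg]Br
Why: Copper-catalysed Grignard opening of the 2,2-disubstituted epoxide at its unhindered CH2 carbon (C3) adds C2 and C1 and leaves the C4 tertiary alcohol with unchanged configuration.

Step 8
Reactants: 12 (R)-1-[(4-methoxybenzyl)oxy]-2-methylpent-4-en-2-ol
Product: 13 (R)-triethyl({1-[(4-methoxybenzyl)oxy]-2-methylpent-4-en-2-yl}oxy)silane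
Conditions: Et3SiOTf, 2,6-lutidine, CH2Cl2, −78 to 0 °C
Reagents that add atoms: triethylsilyl triflate CC[Si](CC)(CC)OS(=O)(=O)C(F)(F)F
Why: Silyl triflate/2,6-lutidine silylation is the standard way to cap a hindered tertiary alcohol, here as the triethylsilyl ether carried to the aldol.

Step 9
Reactants: 13 (R)-triethyl({1-[(4-methoxybenzyl)oxy]-2-methylpent-4-en-2-yl}oxy)silane
Product: 15 (R)-5-[(4-methoxybenzyl)oxy]-4-methyl-4-[(triethylsilyl)oxy]pentan-1-ol, via B-alkyl-9-BBN adduct 14 (not isolated)
Conditions: 9-BBN, THF, 0 °C to rt; then 3 M NaOH, 30% H2O2, 0 °C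
Reagents that add atoms: hydrogen peroxide OO
Why: Anti-Markovnikov hydroboration with 9-BBN followed by alkaline peroxide oxidation turns the terminal alkene into the C1 primary alcohol.

Step 10
Reactants: 15 (R)-5-[(4-methoxybenzyl)oxy]-4-methyl-4-[(triethylsilyl)oxy]pentan-1-ol
Product: 16 (R)-5-[(4-methoxybenzyl)oxy]-4-methyl-4-[(triethylsilyl)oxy]pentyl N,N-diisopropylcarbamate
Conditions: iPr2NCOCl, Et3N, CH2Cl2, reflux
Reagents that add atoms: N,N-diisopropylcarbamoyl chloride CC(C)N(C(C)C)C(=O)Cl
Why: Carbamoylation gives the N,N-diisopropylcarbamate needed as directing and leaving group for the α-lithiation.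

Step 11
Reactants: 16 (R)-5-[(4-methoxybenzyl)oxy]-4-methyl-4-[(triethylsilyl)oxy]pentyl N,N-diisopropylcarbamate; 9 tert-butyldimethyl{[2-(4,4,5,5-tetramethyl-1,3,2-dioxaborolan-2-yl)prop-2-en-1-yl]oxy}silane
Product: 19 α-substituted allylboronate (C14H2(OTBS)–C10(=C9H2)–C1H(Bpin)–C2H2–C3H2–C4(Me)(OSiEt3)–C5H2OPMB; 1S,4R), via lithiated carbamate 17 (not isolated), via boronate complex 18 (not isolated)
Conditions: sBuLi, (+)-sparteine, Et2O, −78 °C, 5 h; then 9, −78 °C, 1 h; then warm to 35 °C
Reagents that add atoms: none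
Why: Hoppe-type deprotonation with sBuLi/(+)-sparteine gives the configurationally stable (R)-α-lithio carbamate, which is borylated by 9 with retention and then undergoes 1,2-migration of the alkenyl group with inversion and loss of carbamate (lithiation–borylation), so the boron-bearing carbon C1 of 19 is set as S by the chiral diamine.

Step 12
Reactants: 19 α-substituted allylboronate (1S,4R); 6 (4-formyl-2-oxo-2,5-dihydrofuran-3-yl)methyl acetate
Product: 21 (8S)-homoallylic alcohol (butenolide C7–C8H(OH)–C9H2–C10(CH2OTBS)=C1H–C2H2–C3H2–C4(Me)(OSiEt3)–C5H2OPMB; 4R; C2 cis to C9 on C1=C10), via borate ester 20 (not isolated)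
Conditions: CH2Cl2, −78 °C to rt; then pH 7 buffer
Reagents that add atoms: none
Why: Uncatalysed allylboration through a closed chair transition state in which 1,2-allylic strain with the C10 CH2OTBS group holds the C1 substituent axial, so the new C8–C9 bond forms with transfer of the C1 boron stereocentre to C8 (8S, aldehyde substituent equatorial) and the C1=C10 alkene emerges with C2 cis to C9.

Step 13
Reactants: 21 (8S)-homoallylic alcohol
Product: 22 C8 isovalerate of 21
Conditions: isovaleryl chloride, pyridine, DMAP (cat.), CH2Cl2, 0 °C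
Reagents that add atoms: isovaleryl chloride CC(C)CC(=O)Cl
Why: DMAP-catalysed acylation of the secondary C8 alcohol with the acid chloride installs the isovalerate of the target under conditions too mild for γ-deprotonation of the butenolide.

Step 14
Reactants: 22 C8 isovalerate with C5 PMB ether
Product: 23 C5 primary alcohol (C4 OSiEt3, C14 OTBS, C8 isovalerate, C13 acetate retained)
Conditions: DDQ, CH2Cl2/pH 7 buffer, 0 °C
Reagents that add atoms: none
Why: DDQ oxidises the electron-rich PMB ether by hydride abstraction and hydrolysis (oxidative debenzylation), which frees the C5 alcohol and spares silyl ethers, esters and the trisubstituted alkene.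

Step 15
Reactants: 23 C5 primary alcohol
Product: 24 seco-aldehyde (γ-unsubstituted butenolide with C5 aldehyde, C4 OSiEt3, C14 OTBS; 4R,8S)
Conditions: Dess–Martin periodinane, NaHCO3, CH2Cl2, 0 °C to rt
Reagents that add atoms: none
Why: Buffered Dess–Martin oxidation converts the neopentyl primary alcohol into the C5 aldehyde, which cannot enolise because C4 is quaternary.

Step 16
Reactants: 24 seco-aldehyde (4R,8S)
Product: 26 ten-membered C5 alcohol (4R,5S,6R,8S; C4 OSiEt3 and C14 OTBS retained), via silyloxyfuran 25 (not isolated)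
Conditions: iPr3SiOTf, Et3N, CH2Cl2, 0 °C; pentane, filtration, concentration; then syringe-pump addition to BF3·OEt2 (2 equiv), CH2Cl2 (about 1 mM), −78 °C; aq. NaHCO3
Reagents that add atoms: none
Why: Proposed new method: soft enolisation (iPr3SiOTf, Et3N) removes a C6 proton, the only one whose loss gives an aromatic 2-silyloxyfuran, and the furan 5-position (C6) then adds to the BF3-bound, non-enolisable C5 aldehyde through an open transition state, the oxocarbenium ion collapsing to the C7=C11 butenolide on loss of silicon; the closest known chemistry is the intermolecular Lewis-acid vinylogous Mukaiyama aldol addition of 2-silyloxyfurans to α-oxygenated aldehydes and the macrocyclising vinylogous aldol reaction of dienolates. The ten-membered carbocycle C1–C10 closes by C5–C6 bond formation in a 10-exo-trig mode, helped by the cis ring alkene C1=C10, the planar furan and quaternary C4, which take out much of the freedom of the tether, and by slow addition at high dilution. C6 is set by C8: A(1,3) strain with the C11 acetoxymethyl group places the C8–H bond in the furan plane, so C9 and the tethered aldehyde lie on the furan face opposite to the isovalerate, which gives 6R from 8S. C5 is set by C4 in the Felkin–Anh sense (C4–OSiEt3 bond anti to the incoming furan, attack past the methyl group), which gives 5S, the epimer that needs a single inversion to reach the epoxide. Site selectivity for C6 over C11 is secured by the C11 substituent, since attack there would build a quaternary centre and lose conjugation, and chemoselectivity rests on the aldehyde being the only Lewis-acid-activated electrophile at −78 °C.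

Step 17
Reactants: 26 ten-membered C5 alcohol
Product: 27 4,5,14-triol (4R,5S,6R,8S)
Conditions: HF·pyridine, pyridine, THF, 0 °C to rt
Reagents that add atoms: none
Why: Fluoride-mediated desilylation with buffered HF·pyridine removes the tertiary triethylsilyl and primary TBS ethers together, while the esters, the lactone and the free C5 alcohol are stable to these mildly acidic conditions.

Step 18
Reactants: 27 4,5,14-triol
Product: 28 4,5-diol enal (C14 aldehyde; 4R,5S,6R,8S)
Conditions: MnO2 (activated, excess), CH2Cl2, rt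
Reagents that add atoms: none
Why: MnO2 oxidises only the allylic primary C14 alcohol, giving the enal and leaving the non-allylic 4,5-diol, and the electron-poor enal so formed no longer invites transannular attack on the epoxide made next.

Step 19
Reactants: 28 4,5-diol enal
Product: 29 target CNP0289605.1 (4R,5R,6R,8S)
Conditions: PPh3, DIAD, toluene, 0 °C to rt
Reagents that add atoms: none
Why: Mitsunobu cyclodehydration: the PPh3/DIAD betaine activates the secondary C5 hydroxyl as an oxyphosphonium ion and the tertiary C4 oxygen displaces it intramolecularly (3-exo-tet) with inversion at C5 (5S to 5R) and retention at C4, giving the trans-epoxide.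

**Compound list**

1 | 2-butyne-1,4-diol | OCC#CCO | starting material
2 | carbomagnesiation adduct (vinyl on C7 trans to C11–Mg; tris(chloromagnesium) species) | C=C/C(CO[Mg]Cl)=C(/[Mg]Cl)CO[Mg]Cl | intermediate
3 | 3-(hydroxymethyl)-4-vinylfuran-2(5H)-one | OCC1=C(C=C)COC1=O | intermediate
4 | (2-oxo-4-vinyl-2,5-dihydrofuran-3-yl)methyl acetate | CC(=O)OCC1=C(C=C)COC1=O | intermediate
5 | secondary ozonide of 4, [2-oxo-4-(1,2,4-trioxolan-3-yl)-2,5-dihydrofuran-3-yl]methyl acetate | CC(=O)OCC1=C(C2OOCO2)COC1=O | intermediate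
6 | (4-formyl-2-oxo-2,5-dihydrofuran-3-yl)methyl acetate | CC(=O)OCC1=C(C=O)COC1=O | intermediate
7 | 2-bromoprop-2-en-1-ol | OCC(Br)=C | starting material
8 | [(2-bromoprop-2-en-1-yl)oxy](tert-butyl)dimethylsilane | C=C(Br)CO[Si](C)(C)C(C)(C)C | intermediate
9 | tert-butyldimethyl{[2-(4,4,5,5-tetramethyl-1,3,2-dioxaborolan-2-yl)prop-2-en-1-yl]oxy}silane | C=C(B1OC(C)(C)C(C)(C)O1)CO[Si](C)(C)C(C)(C)C | intermediate
10 | (S)-2-methylglycidol, (S)-(2-methyloxiran-2-yl)methanol | C[C@]1(CO)CO1 | starting material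
11 | (R)-2-{[(4-methoxybenzyl)oxy]methyl}-2-methyloxirane | C[C@]1(COCc2ccc(OC)cc2)CO1 | intermediate
12 | (R)-1-[(4-methoxybenzyl)oxy]-2-methylpent-4-en-2-ol | C[C@](O)(COCc1ccc(OC)cc1)CC=C | intermediate
13 | (R)-triethyl({1-[(4-methoxybenzyl)oxy]-2-methylpent-4-en-2-yl}oxy)silane | C[C@](O[Si](CC)(CC)CC)(COCc1ccc(OC)cc1)CC=C | intermediate
14 | B-alkyl-9-BBN adduct of 13 (boron on C1) | C[C@](O[Si](CC)(CC)CC)(COCc1ccc(OC)cc1)CCCB1C2CCCC1CCC2 | intermediate
15 | (R)-5-[(4-methoxybenzyl)oxy]-4-methyl-4-[(triethylsilyl)oxy]pentan-1-ol | C[C@](O[Si](CC)(CC)CC)(COCc1ccc(OC)cc1)CCCO | intermediate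
16 | (R)-5-[(4-methoxybenzyl)oxy]-4-methyl-4-[(triethylsilyl)oxy]pentyl N,N-diisopropylcarbamate | C[C@](O[Si](CC)(CC)CC)(COCc1ccc(OC)cc1)CCCOC(=O)N(C(C)C)C(C)C | intermediate
17 | (1R,4R)-1-lithio derivative of carbamate 16 (as its (+)-sparteine complex) | C[C@](O[Si](CC)(CC)CC)(COCc1ccc(OC)cc1)CC[C@@H]([Li])OC(=O)N(C(C)C)C(C)C | intermediate
18 | lithium boronate complex from 17 and 9 (boron bound to C1, pinacol and the 2-substituted vinyl group) | C[C@](O[Si](CC)(CC)CC)(COCc1ccc(OC)cc1)CC[C@@H]([B-]2(C(=C)CO[Si](C)(C)C(C)(C)C)OC(C)(C)C(C)(C)O2)OC(=O)N(C(C)C)C(C)C.[Li+] | intermediate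
19 | tert-butyldimethyl{[(3S,6R)-7-[(4-methoxybenzyl)oxy]-6-methyl-2-methylidene-3-(4,4,5,5-tetramethyl-1,3,2-dioxaborolan-2-yl)-6-[(triethylsilyl)oxy]heptyl]oxy}silane (1S,4R in germacrane numbering) | C[C@](O[Si](CC)(CC)CC)(COCc1ccc(OC)cc1)CC[C@H](B2OC(C)(C)C(C)(C)O2)C(=C)CO[Si](C)(C)C(C)(C)C | intermediate
20 | pinacol borate ester of alcohol 21 (O8–B) | CC(=O)OCC1=C(COC1=O)[C@@H](OB2OC(C)(C)C(C)(C)O2)C/C(CO[Si](C)(C)C(C)(C)C)=C\CC[C@@](C)(O[Si](CC)(CC)CC)COCc1ccc(OC)cc1 | intermediate
21 | {4-[(1S,3E,7R)-3-{[(tert-butyldimethylsilyl)oxy]methyl}-1-hydroxy-8-[(4-methoxybenzyl)oxy]-7-methyl-7-[(triethylsilyl)oxy]oct-3-en-1-yl]-2-oxo-2,5-dihydrofuran-3-yl}methyl acetate (4R,8S) | CC(=O)OCC1=C(COC1=O)[C@@H](O)C/C(CO[Si](C)(C)C(C)(C)C)=C\CC[C@@](C)(O[Si](CC)(CC)CC)COCc1ccc(OC)cc1 | intermediate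
22 | C8 3-methylbutanoate of 21 (4R,8S) | CC(=O)OCC1=C(COC1=O)[C@@H](OC(=O)CC(C)C)C/C(CO[Si](C)(C)C(C)(C)C)=C\CC[C@@](C)(O[Si](CC)(CC)CC)COCc1ccc(OC)cc1 | intermediate
23 | C5 primary alcohol (PMB removed; 4R,8S) | CC(=O)OCC1=C(COC1=O)[C@@H](OC(=O)CC(C)C)C/C(CO[Si](C)(C)C(C)(C)C)=C\CC[C@@](C)(O[Si](CC)(CC)CC)CO | intermediate
24 | seco-aldehyde: γ-unsubstituted butenolide with C5 aldehyde, C4 OSiEt3, C14 OTBS (4R,8S) | CC(=O)OCC1=C(COC1=O)[C@@H](OC(=O)CC(C)C)C/C(CO[Si](C)(C)C(C)(C)C)=C\CC[C@@](C)(O[Si](CC)(CC)CC)C=O | intermediate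
25 | 2-(triisopropylsilyloxy)furan of 24 (furan O–C12(OSi)=C11–C7=C6H) | CC(=O)OCc1c(O[Si](C(C)C)(C(C)C)C(C)C)occ1[C@@H](OC(=O)CC(C)C)C/C(CO[Si](C)(C)C(C)(C)C)=C\CC[C@@](C)(O[Si](CC)(CC)CC)C=O | intermediate
26 | ten-membered C5 alcohol, germacra-1(10),7(11)-dien-12,6-olide with 5-OH, 4-OSiEt3, 14-OTBS, 8-isovalerate, 13-acetate (4R,5S,6R,8S) | CC(=O)OCC1=C2[C@@H](OC(=O)CC(C)C)C/C(CO[Si](C)(C)C(C)(C)C)=C\CC[C@@](C)(O[Si](CC)(CC)CC)[C@@H](O)[C@@H]2OC1=O | intermediate
27 | 4,5,14-triol (4R,5S,6R,8S) | CC(=O)OCC1=C2[C@@H](OC(=O)CC(C)C)C/C(CO)=C\CC[C@@](C)(O)[C@@H](O)[C@@H]2OC1=O | intermediate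
28 | 4,5-diol 14-al (4R,5S,6R,8S) | CC(=O)OCC1=C2[C@@H](OC(=O)CC(C)C)C/C(C=O)=C\CC[C@@](C)(O)[C@@H](O)[C@@H]2OC1=O | intermediate
29 | CNP0289605.1, (4R,5R,6R,8S)-13-acetoxy-4,5-epoxy-8-(3-methylbutanoyloxy)-14-oxogermacra-1(10)E,7(11)-dien-12,6-olide | CC(=O)OCC1=C2[C@@H](OC(=O)CC(C)C)C/C(C=O)=C\CC[C@@]3(C)O[C@@H]3[C@@H]2OC1=O | target

**Totals**

Total step count: 19. Longest linear sequence: 14 steps (steps 6–19, from (S)-2-methylglycidol 10).

**Steps most likely to fail**

1. Step 16 (macro-aldol). The strained ten-membered closure may be outrun by bimolecular aldol addition to oligomers or by Lewis-acid ionisation of the C13 acetate of the silyloxyfuran, and the aldehyde face may be chosen against the Felkin–Anh model. Fallback with known reactions only: form C5–C6 intermolecularly and close the carbocycle by ring-closing metathesis at C1=C10. It sets out from 9, 6 and 11 and returns at 26.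
 - Vinylboronate 9 is homologated with LiCH2Cl (ICH2Cl, nBuLi, THF, −78 °C to rt; Matteson homologation) to the allylboronate tert-butyldimethyl{[2-(pinacolborylmethyl)prop-2-en-1-yl]oxy}silane F1.
 - Chiral-phosphoric-acid-catalysed allylboration of aldehyde 6 with F1 (the TRIP enantiomer that gives the 8S carbinol) affords the (8S)-homoallylic alcohol with a C10 methylidene group F2, which is acylated (isovaleryl chloride, pyridine, DMAP) to the isovalerate F3.
 - In parallel, epoxide 11 is opened with allylmagnesium chloride/CuI to the tertiary alcohol F4, silylated (Et3SiOTf, 2,6-lutidine) to the triethylsilyl ether F5, freed from PMB (DDQ) to the primary alcohol F6, and oxidised (Dess–Martin periodinane) to the aldehyde F7.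
 - F3 is converted (iPr3SiOTf, Et3N) into the silyloxyfuran F8, which adds to F7 under BF3·OEt2 at −78 °C (intermolecular vinylogous Mukaiyama aldol) to give, after separation of diastereomers, the (5S,6R) aldol adduct F9.
 - Ring-closing metathesis of F9 (second-generation Grubbs catalyst, toluene, 80 °C, high dilution) joins C1 to C10 with loss of ethene and gives 26; the cis ring alkene is expected to predominate.

2. Step 19 (epoxide closure). Activation of the C5 hydroxyl, flanked by quaternary C4 and by C6, may be slow, and elimination across C5–C6 towards the γ-alkylidene butenolide (the C6 hydrogen is γ-acidic) may compete with the 3-exo-tet displacement. Fallback: sulfonate displacement triggered by desilylation, with the order of epoxide and enal formation reversed. It sets out from 26 and returns at 29.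
 - The C5 hydroxyl of 26 is mesylated (MsCl, Et3N, CH2Cl2, −20 °C) to the C5 mesylate F10.
 - Bu4NF (THF, 0 °C) removes both silyl groups, and the C4 alkoxide set free displaces the mesylate with inversion at C5 to give the 4,5-epoxy C14 allylic alcohol F11.
 - MnO2 (CH2Cl2, rt) oxidises F11 to 29.

3. Step 12 (allylboration). Partial racemisation of the lithiated carbamate before borylation, or leakage through the chair with the C1 substituent equatorial, would erode the configuration at C8. Fallback: reagent-controlled reduction instead of chirality transfer. It sets out from 21 (as its C8 epimer mixture) and returns at 21.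
 - Dess–Martin oxidation (NaHCO3, CH2Cl2) gives the C8 ketone F12.
 - Reduction with (R)-2-methyl-CBS-oxazaborolidine and catecholborane (toluene, −78 °C), the sp2-bound butenolide acting as the large group, returns (8S)-21.

**Further compounds**

F1 | step 16 | tert-butyldimethyl{[2-(pinacolborylmethyl)prop-2-en-1-yl]oxy}silane | C=C(CB1OC(C)(C)C(C)(C)O1)CO[Si](C)(C)C(C)(C)C
F2 | step 16 | (8S)-homoallylic alcohol with C10 methylidene (butenolide C7–C8H(OH)–C9H2–C10(=CH2)–C14H2OTBS) | CC(=O)OCC1=C(COC1=O)[C@@H](O)CC(=C)CO[Si](C)(C)C(C)(C)C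
F3 | step 16 | C8 isovalerate of F2 | CC(=O)OCC1=C(COC1=O)[C@@H](OC(=O)CC(C)C)CC(=C)CO[Si](C)(C)C(C)(C)C
F4 | step 16 | (R)-1-[(4-methoxybenzyl)oxy]-2-methylhex-5-en-2-ol | C[C@](O)(COCc1ccc(OC)cc1)CCC=C
F5 | step 16 | triethylsilyl ether of F4 | C[C@](O[Si](CC)(CC)CC)(COCc1ccc(OC)cc1)CCC=C
F6 | step 16 | (R)-2-methyl-2-[(triethylsilyl)oxy]hex-5-en-1-ol | C[C@](O[Si](CC)(CC)CC)(CO)CCC=C
F7 | step 16 | (R)-2-methyl-2-[(triethylsilyl)oxy]hex-5-enal | C[C@](O[Si](CC)(CC)CC)(C=O)CCC=C
F8 | step 16 | 2-(triisopropylsilyloxy)furan of F3 | CC(=O)OCc1c(O[Si](C(C)C)(C(C)C)C(C)C)occ1[C@@H](OC(=O)CC(C)C)CC(=C)CO[Si](C)(C)C(C)(C)C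
F9 | step 16 | (4R,5S,6R,8S) intermolecular aldol adduct, diene for ring-closing metathesis | CC(=O)OCC1=C([C@@H](OC(=O)CC(C)C)CC(=C)CO[Si](C)(C)C(C)(C)C)[C@H]([C@H](O)[C@@](C)(CCC=C)O[Si](CC)(CC)CC)OC1=O
F10 | step 19 | C5 methanesulfonate of 26 | CC(=O)OCC1=C2[C@@H](OC(=O)CC(C)C)C/C(CO[Si](C)(C)C(C)(C)C)=C\CC[C@@](C)(O[Si](CC)(CC)CC)[C@@H](OS(C)(=O)=O)[C@@H]2OC1=O
F11 | step 19 | 4,5-epoxy C14 allylic alcohol (4R,5R,6R,8S) | CC(=O)OCC1=C2[C@@H](OC(=O)CC(C)C)C/C(CO)=C\CC[C@@]3(C)O[C@@H]3[C@@H]2OC1=O
F12 | step 12 | C8 ketone of 21 | CC(=O)OCC1=C(COC1=O)C(=O)C/C(CO[Si](C)(C)C(C)(C)C)=C\CC[C@@](C)(O[Si](CC)(CC)CC)COCc1ccc(OC)cc1
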